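Watch G first.

| flask | G | L | Z | remark | time |
|---|---|---|---|---|---|
| ochre | 1.8 M | 200 mM (held) | 14 mM | run made earlier |  |
| elm | 1.8 M | 200 mM (held) | 9.0 mM |  | 4.0 min |
| maple | 1.8 M | 200 mM (held) | 9.0 mM |  | 10 min |

- ochre (time / s: J / %, G / %, Q / %): 20.0: 1.2, 97.7, 0.6; 40.0: 4.8, 92.5, 2.5; 50.0: 6.8, 91.6, 3.4; 80.0: 8.3, 84.9, 4.7

(standard deviation of a reading: 1 percentage point)

- at the start none of L is in solution
- no earlier run changes the charge of Z; that part of a forecast is a guess

- which of these there is most of at the end, counted by the G in it, elm (Q / G / J)
- which of these there is most of at the end, counted by the G in it, maple (Q / G / J)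
- how much there is at the end of the one of these that leads, in percent of the G charged: elm
- how much there is at the end of the one of these that leads, in percent of the G charged: maple

**The mean.** We replace ochre's curve by one number. The mean loss constant, the logarithm of G charged over G left divided by the time, is 0.123 /min at ochre's last reading. We treat it as a pseudo-first-order constant, and it carries the scatter of that reading.

**The bracket.** Ochre had more Z than elm and maple, and no earlier run changes Z. If the loss ignores Z, the constant stands, and G ends at 61.2 % in elm and 29.3 % in maple. These are our low ends. If the loss goes in proportion to Z, G ends at 72.9 % in elm and 45.4 % in maple. These are our high ends.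

**The error.** Ochre's reading at 50.0 s gives a smaller mean, 0.105 /min. That gap measures what one mean costs: it lifts maple's low end by 5.6 percentage points. The hand goes no further.

**The leader.** Elm's low end leaves G above J and Q together, so by this reckoning G leads elm. Maple's high end leaves J and Q together above G, so maple stays open.

**The forecast.** The forecast gave G the lead in both, at 72 % in elm and 43 % in maple, nearer our high ends, on this ground: “The Z order is untested, so I guess first order”.

**The result.** In elm the leader is G, at 61.8 %. In maple the leader is Q, at 48.3 %, and G stands at 35.2 %.

    L ⇌ E, rate k1*(csat - [E]) (kL = 0.0382 /s)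
    G + E ⇌ Q (K = 150 /M, k = 0.00931 /M/s)
    2 X → D (k = 0.0548 /M/s)
    G + E ⇌ J (K = 2.57 /M, k = 0.0208 /M/s)
    J + X ⇌ Q + X, rate k5*[X]*[J] forward; the back reaction follows from the equilibrium constant (k = 0.129 /M/s)
    Z → X (k = 0.00247 /s)

Changing Z from ochre's amount to elm's leaves ochre's last G at 85.3 %, against 85.2 %. Maple's own mean constant is 0.104 /min, less than the mean read on ochre.

**At six minutes.** For maple read at 6.0 min, ochre's mean constant gives G 47.8 %. The computed flask holds 50.3 % of G, and its leader there is G.

The readings were generated by integration with constants of no real substance; scatter was added.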